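## Structural features

The target is a pentabrominated diphenyl ether: two benzene rings, ring A and ring B, joined only by an ether oxygen between C2 of ring A and C1' of ring B. It has no stereocentre, so no two stereocentres stand next to each other and nothing stereochemical has to be set. Ring A is numbered so that C1 carries the free hydroxyl, C2 the aryloxy group, C3 hydrogen and C4, C5 and C6 bromine; ring B is a 2',4'-dibromophenyl group. The fragile parts are the five aryl C–Br bonds (exchange with alkyllithiums, insertion of zerovalent palladium, hydrogenolysis) and the electron-rich phenol, which over-brominates to bromodienones. The real difficulty is regiochemical, not skeletal. C4 and C6 are para and ortho to the hydroxyl and take bromine readily, but C5 is meta to it, so no phenol-directed substitution reaches C5; ring B must also stop at two bromines while ring A takes three. The key step exploits the fact that the triad C6–C1(OH)–C2(OAr) of ring A is C2–C3–C4 of a 4-aryloxyacetoacetate and that C3–C4–C5 is a malondialdehyde unit, so ring A can be closed from two open chains with ring B and its bromines already on the oxygen. The ester that this annulation leaves on C6 lies ortho to C5, can deliver bromine there, and is itself exchangeable for bromine once the hydroxyl is free.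

## Logic of the disconnections

16 from 14 (through 15). The bonds cut are C4–Br and C6–Br, the latter traced back to a carboxyl group. Both carbons are para and ortho to the free hydroxyl on C1, and a carboxyl group ortho to a phenol is displaced by ipso attack of electrophilic bromine with loss of CO2. The gain is that two of the five bromines disappear and the C6 substituent becomes a group that can do work before it leaves. The demand is that the forward step spends two equivalents of electrophilic bromine on ring A only, leaves C3 and ring B alone, and does not push the product on to a bromodienone.

14 from 13. The O–CH3 bond on the C1 oxygen is added back. A free hydroxyl would send electrophilic bromine to C4 and C6 at once and destroy the carboxyl handle before C5 is served, so the phenol is masked during the C5 bromination. There is no gain in size, only in control of the order of events. The demand is an ether cleavage that spares the diaryl ether and three C–Br bonds.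

13 from 12. The bond cut is C5–Br. C5 is meta to the C1 oxygen but is the only C–H ortho to the C6 carboxyl, which can hold a metal at that carbon. The gain is a ring A free of bromine, a plain 2,3-dioxygenated benzoic acid. The demand is metalation at C5 alone by a catalyst that never inserts into the C–Br bonds of ring B, with a bromine source that does not displace the carboxyl group.

12 from 10 (through 11). The O–CH3 bond of the ether is cut and the acid is returned to its methyl ester. This is functional-group adjustment only, and it brings the intermediate back to the direct product of the ring synthesis. The demand is that the chelated, flanked phenol is alkylated fully before the ester is hydrolysed.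

10 from 6 and 7 (through 9 and 8). The bonds cut are C2–C3 and C5–C6, which opens ring A into a four-carbon 1,3-dinucleophile (C6, C1, C2 and the ester carbon) and a three-carbon 1,3-dielectrophile (C3, C4, C5). The cut places hydroxyl, aryloxy and ester on three adjacent carbons exactly as an acetoacetate chain carries them, and it removes the only ring formed in the route. The demand is that the dinucleophile reacts first at its terminal carbon and then at its central carbon; because 7 is symmetrical no other regiochemical question arises.

6 from 4 (through 5), and 4 from 3. The two O–Si bonds are cut in turn, taking the diene back to a β-keto ester. The gain is a stable, storable precursor. The demand is that the base of the second silylation removes the hydrogen on the aryloxy-bearing carbon and not one on ring B.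

3 from 1 and 2. The bond cut is that between the phenol oxygen and the C4 methylene of the keto ester. This leads to two commercial compounds, one of which brings the complete bromine pattern of ring B. The demand is that O-alkylation outruns self-condensation of 2.

## Other disconnections considered

Alternative 1: The cut is in ring B, at O–C1' and C2'–Br, so that ring B is an aryne and ring A a purchased phenol. In the forward key step fluoride would release the aryne from 2-(trimethylsilyl)phenyl triflate A1, the caesium phenoxide of 4-bromo-2-methoxyphenol A2 would add to it, and the resulting ortho-aryloxy aryl anion would take bromine from 1,2-dibromotetrachloroethane A3 to give 4-bromo-1-(2-bromophenoxy)-2-methoxybenzene A4.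
- In its favour: A2 brings the awkward C5 bromine of ring A already in place, para to the future ether oxygen. That is better than the chosen plan, where C5 needs a directed C–H bromination. The aryne is symmetrical, so the addition raises no regiochemical question, which equals the symmetrical dielectrophile 7. A4 would be about three steps from 16 against four from 10, so step economy is better.
- Against it: the aryl anion beside the new ether oxygen is usually protonated by solvent or phenol faster than it meets an external halogen donor, and A3 could also brominate the electron-rich phenoxide. More seriously, A4 lacks the C4' bromine. It would have to be introduced late by electrophilic substitution on a ring already deactivated by one bromine, in competition with C6' and, after ether cleavage, with the far more reactive ring A.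
- Comparison: on structure, the chosen plan buys the full ring B pattern in 1 and never has to tell the rings apart, whereas this plan buys the ring A bromine and leaves ring B open. On mechanism, it depends on outrunning a proton transfer, where the chosen plan relies on two catalytic Mukaiyama-type bond formations whose order is inherent.

Alternative 2: Ring A is cut at C2–C3 and C1–C6 into a pyrone diene and an alkyne that already carries the ether oxygen. In the forward key step 2-[(2,4-dibromophenoxy)ethynyl]-4,4,5,5-tetramethyl-1,3,2-dioxaborolane A6 would add across C3 and C6 of 5-bromo-2-pyrone A5 in a Diels–Alder reaction. Decarboxylative aromatisation of the bridged lactone would give 2-[5-bromo-2-(2,4-dibromophenoxy)phenyl]-4,4,5,5-tetramethyl-1,3,2-dioxaborolane A7. Oxidation of the C–B bond would then give 5-bromo-2-(2,4-dibromophenoxy)phenol A8, and phenol-directed bromination at C4 and C6 would give 16.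
- In its favour: one step fixes the C1 oxygen (as boron), the C2 aryloxy group and the C5 bromine. No protecting group and no C–H functionalisation are needed, and A7 is two steps from 16. On the C5 problem and on step count after the key step this is better than the chosen plan. It is the equal of the chosen plan in building ring A by annulation while taking ring B with both bromines from 1.
- Against it: A6 is a push–pull ynol ether. Its preparation passes through the ethynyl ether of 1, normally made by alkyllithium-induced elimination, which collides with the bromines of ring B. The cycloaddition and aromatisation need high temperature, where aryloxyalkynes are labile.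
- Comparison: on mechanism, the orientation rests on polarity matching. The boron-bearing alkyne carbon, β to oxygen, must act as the nucleophilic terminus and bond to C6 of A5; the opposite orientation would put bromine on C4. In the chosen plan symmetry removes this question.

Alternative 3: Ring B is cut at C1'–C2' and C5'–C6' and built directly on the ether oxygen. In the forward key step 4-bromo-1-(ethynyloxy)-2-methoxybenzene A10, the ethynyl ether of A2, would add across C3 and C6 of 3,5-dibromo-2-pyrone A9, and decarboxylative aromatisation would give 4-bromo-1-(2,4-dibromophenoxy)-2-methoxybenzene A11. Ether cleavage would give A8 and bromination at C4 and C6 would give 16.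
- In its favour: A9 is a reactive ambiphilic diene, well matched to an electron-rich alkyne, with the nucleophilic terminal carbon expected to bond to its C6. Both ring B bromines arrive together and the C5 bromine is bought in A2. The whole route could be about five steps, so it is better than the chosen plan in step count and in the handling of C5. It is equal to it in the final phenol-directed bromination.
- Against it: A10 has to be made from A2 through a dichlorovinyl ether and an alkyllithium elimination, in the presence of an aryl bromide. Terminal aryl ynol ethers are thermally sensitive, while the cycloaddition needs heat.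
- Comparison: on structure, the ring B pattern depends entirely on the orientation of the cycloaddition (the reverse orientation gives a 3',5'-dibromo ring), whereas the chosen plan buys that pattern in 1 and cannot get it wrong.

Key step: step 4

Remark on the chemistry: the enol-ether geometries of 4, 5 and 6 are not controlled and need not be, because both double bonds of 6 end up in the aromatic ring; one isomer is drawn for 4 and 6.

## Route

Step 1
Reactants: 1 2,4-dibromophenol; 2 methyl 4-chloroacetoacetate (methyl 4-chloro-3-oxobutanoate)
Product: 3 methyl 4-(2,4-dibromophenoxy)-3-oxobutanoate
Conditions: NaH (2.1 equiv), THF, 0 → 60 °C; aq. HCl work-up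
Reagents that add atoms: none
Why: Williamson ether synthesis (SN2): one equivalent of hydride makes the phenoxide and the second turns 2 into its sodium enolate, which shields the ketone and C2 while the primary chloride is displaced; the aryl bromides are inert to these conditions.

Step 2
Reactants: 3 methyl 4-(2,4-dibromophenoxy)-3-oxobutanoate
Product: 4 methyl 4-(2,4-dibromophenoxy)-3-(trimethylsilyloxy)but-2-enoate (Z/E mixture)
Conditions: Me3SiCl (1.5 equiv), Et3N (1.6 equiv), toluene, 20 °C, 48 h; filtration under N2
Reagents that add atoms: chlorotrimethylsilane, C[Si](C)(C)Cl
Why: O-silylation of the enolised β-keto ester by silyl chloride and tertiary amine (silyl enol ether formation); the enol conjugated to the ester is the one trapped, and nothing else in 3 reacts.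

Step 3
Reactants: 4 methyl 4-(2,4-dibromophenoxy)-3-(trimethylsilyloxy)but-2-enoate
Product: 6 1-methoxy-1,3-bis(trimethylsilyloxy)-4-(2,4-dibromophenoxy)buta-1,3-diene, via lithium dienolate 5 (not isolated)
Conditions: LiN(i-Pr)2 (1.1 equiv), THF, −78 °C, 1 h; Me3SiCl (1.2 equiv), −78 → 20 °C; hexane, filtration, concentration; used crude
Reagents that add atoms: chlorotrimethylsilane, C[Si](C)(C)Cl
Why: Kinetic γ-deprotonation of the silyl enol ether ester at the aryloxy-bearing carbon gives the extended enolate 5, which is silylated on oxygen (standard route to 1,3-bis(silyloxy)-1,3-dienes). This hydrogen is far more acidic than any ring B hydrogen, so at −78 °C with a near-stoichiometric amide base neither ring metalation nor bromine migration is expected.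

Step 4
Reactants: 6 1-methoxy-1,3-bis(trimethylsilyloxy)-4-(2,4-dibromophenoxy)buta-1,3-diene; 7 1,1,3,3-tetramethoxypropane
Product: 10 methyl 3-(2,4-dibromophenoxy)-2-hydroxybenzoate, via open-chain adduct 8 (not isolated), via cyclohexanone ester 9 (not isolated)
Conditions: 7 (1.1 equiv), Me3SiOTf (0.2 equiv), CH2Cl2, −78 → 20 °C, 14 h; then 10 % aq. HCl
Reagents that add atoms: none
Why: This is a formal [3+3] cyclocondensation, and the closest known reaction type is the Me3SiOTf-catalysed salicylate synthesis from 1,3-bis(silyloxy)-1,3-dienes and 1,3-bis-acetals, which accepts heteroatom substituents on the diene terminus. The silyl triflate ionises one acetal of 7 to an oxocarbenium ion, which the terminal, aryloxy-bearing carbon of 6 attacks in a vinylogous Mukaiyama aldol step (bond C2–C3) to give 8 and methoxytrimethylsilane. Ionisation of the second acetal is followed by attack of the central carbon of the remaining silyl enol ether (bond C5–C6) in a 6-(enolexo)-exo-trig closure that gives 9 and returns the catalyst. Loss of two molecules of methanol, driven by aromatisation and completed by the acidic work-up, should deliver phenol 10. No stereocentre survives into 10; those of 8 and 9 are transient and need no control. The selectivity required is the order terminal carbon first, central carbon second, which is the inherent order of nucleophilicity of the diene. Because 7 is symmetrical there is no regiochemical alternative: the aryloxy group must end on C2 and the ester on C6. The mild Lewis acid at low temperature should leave the aryl ether bond and both C–Br bonds untouched.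

Step 5
Reactants: 10 methyl 3-(2,4-dibromophenoxy)-2-hydroxybenzoate
Product: 12 3-(2,4-dibromophenoxy)-2-methoxybenzoic acid, via O-methyl ester 11 (not isolated)
Conditions: MeI (1.5 equiv), K2CO3 (2 equiv), DMF, 40 °C; then 2 M aq. NaOH, MeOH, 60 °C; HCl to pH 2
Reagents that add atoms: iodomethane, CI; sodium hydroxide, [Na+].[OH-]
Why: Williamson O-methylation of the chelated phenol followed in the same flask by saponification (acyl–oxygen cleavage) of an ester with only one ortho substituent; excess iodomethane is destroyed by the hydroxide. Masking the hydroxyl switches off ipso-bromodecarboxylation during the next step.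

Step 6
Reactants: 12 3-(2,4-dibromophenoxy)-2-methoxybenzoic acid
Product: 13 6-bromo-3-(2,4-dibromophenoxy)-2-methoxybenzoic acid
Conditions: Pd(OAc)2 (10 mol %), NBS (1.2 equiv), KOAc (0.3 equiv), ClCH2CH2Cl, 70 °C, dark
Reagents that add atoms: N-bromosuccinimide, O=C1CCC(=O)N1Br
Why: Carboxylate-directed ortho C–H halogenation by divalent palladium: carboxylate coordination and concerted metalation–deprotonation give a five-membered palladacycle at C5, the only C–H ortho to the carboxyl; oxidation by NBS to tetravalent palladium and C–Br reductive elimination follow, and no zerovalent palladium arises that could insert into the aryl bromides. Any uncatalysed substitution is expected at C5 (para to the aryloxy oxygen, the C1 methoxy being twisted out of conjugation) or at C4, and both carbons carry bromine in 16.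

Step 7
Reactants: 13 6-bromo-3-(2,4-dibromophenoxy)-2-methoxybenzoic acid
Product: 14 6-bromo-3-(2,4-dibromophenoxy)-2-hydroxybenzoic acid
Conditions: BBr3 (3 equiv), CH2Cl2, −78 → 0 °C; H2O
Reagents that add atoms: none
Why: Lewis-acid cleavage of an aryl methyl ether: boron binds the methoxy oxygen, helped by chelation to the neighbouring carboxyl, and bromide removes the methyl group by SN2; diaryl ethers and aryl bromides are inert to BBr3. Loss of CO2 at this stage would be harmless, since the resulting phenol is brominated to 16 by the same reagent in step 8.

Step 8
Reactants: 14 6-bromo-3-(2,4-dibromophenoxy)-2-hydroxybenzoic acid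
Product: 16 2,3,4-tribromo-6-(2,4-dibromophenoxy)phenol, via C4-bromo acid 15 (not isolated)
Conditions: Br2 (2.1 equiv), AcOH–H2O, 20 °C; aq. NaHSO3 work-up
Reagents that add atoms: bromine, BrBr
Why: Phenol-directed electrophilic bromination at C4 (para) should give 15; ipso attack at C6 (ortho) then forms a bromocyclohexadienone carboxylic acid that loses CO2 (bromodecarboxylation, the known behaviour of salicylic acids). The positions left, C3 and those of ring B, are not activated by the hydroxyl, and the bisulfite wash reduces any bromodienone from excess bromine back to the phenol.

## Compound list

1 | 2,4-dibromophenol | Oc1ccc(Br)cc1Br | starting material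
2 | methyl 4-chloroacetoacetate (methyl 4-chloro-3-oxobutanoate) | COC(=O)CC(=O)CCl | starting material
3 | methyl 4-(2,4-dibromophenoxy)-3-oxobutanoate | COC(=O)CC(=O)COc1ccc(Br)cc1Br | intermediate
4 | methyl 4-(2,4-dibromophenoxy)-3-(trimethylsilyloxy)but-2-enoate (Z isomer drawn; mixture serves) | COC(=O)/C=C(\O[Si](C)(C)C)COc1ccc(Br)cc1Br | intermediate
5 | lithium dienolate of 4: lithium 4-(2,4-dibromophenoxy)-1-methoxy-3-(trimethylsilyloxy)buta-1,3-dien-1-olate (geometry undefined) | [Li+].COC([O-])=CC(O[Si](C)(C)C)=COc1ccc(Br)cc1Br | intermediate (not isolated)
6 | 1-methoxy-1,3-bis(trimethylsilyloxy)-4-(2,4-dibromophenoxy)buta-1,3-diene (one geometric isomer drawn; mixture serves) | CO/C(O[Si](C)(C)C)=C/C(O[Si](C)(C)C)=C/Oc1ccc(Br)cc1Br | intermediate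
7 | 1,1,3,3-tetramethoxypropane | COC(OC)CC(OC)OC | starting material
8 | open-chain adduct: 4-(2,4-dibromophenoxy)-1,5,7,7-tetramethoxy-1-(trimethylsilyloxy)hept-1-en-3-one (silyl enol ether of the β-keto ester, ketene acetal form drawn; diastereomer mixture) | COC(O[Si](C)(C)C)=CC(=O)C(Oc1ccc(Br)cc1Br)C(OC)CC(OC)OC | intermediate (not isolated)
9 | cyclohexanone ester: methyl 3-(2,4-dibromophenoxy)-4,6-dimethoxy-2-oxocyclohexane-1-carboxylate (diastereomer mixture) | COC(=O)C1C(OC)CC(OC)C(Oc2ccc(Br)cc2Br)C1=O | intermediate (not isolated)
10 | methyl 3-(2,4-dibromophenoxy)-2-hydroxybenzoate | COC(=O)c1cccc(Oc2ccc(Br)cc2Br)c1O | intermediate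
11 | O-methyl ester: methyl 3-(2,4-dibromophenoxy)-2-methoxybenzoate | COC(=O)c1cccc(Oc2ccc(Br)cc2Br)c1OC | intermediate (not isolated)
12 | 3-(2,4-dibromophenoxy)-2-methoxybenzoic acid | OC(=O)c1cccc(Oc2ccc(Br)cc2Br)c1OC | intermediate
13 | 6-bromo-3-(2,4-dibromophenoxy)-2-methoxybenzoic acid | OC(=O)c1c(OC)c(Oc2ccc(Br)cc2Br)ccc1Br | intermediate
14 | 6-bromo-3-(2,4-dibromophenoxy)-2-hydroxybenzoic acid | OC(=O)c1c(O)c(Oc2ccc(Br)cc2Br)ccc1Br | intermediate
15 | C4-bromo acid: 5,6-dibromo-3-(2,4-dibromophenoxy)-2-hydroxybenzoic acid | OC(=O)c1c(O)c(Oc2ccc(Br)cc2Br)cc(Br)c1Br | intermediate (not isolated)
16 | 2,3,4-tribromo-6-(2,4-dibromophenoxy)phenol | Oc1c(Oc2ccc(Br)cc2Br)cc(Br)c(Br)c1Br | target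

## Step count and least certain steps

Total step count: 8 steps. Longest linear sequence: 8 steps (from 1 or 2 to 16); 7 enters at step 4.

Step 4 (key step). The most likely failure is protodesilylation of 6 back to 3 before the first C–C bond forms. The terminal carbon carries the aryloxy group and is more hindered and less nucleophilic than in an unsubstituted diene, and crude 6 may carry traces of acid or amine salt. A stall before the second ring-forming attack is a lesser risk. The fallback gives up the annulation and makes the diaryl ether bond by oxidative copper coupling. It sets out from 1, which would be coupled with [2-methoxy-3-(methoxycarbonyl)phenyl]boronic acid F1 (Cu(OAc)2, pyridine, 4 Å molecular sieves, CH2Cl2, air, 20 °C; Chan–Lam coupling, which leaves aryl bromides alone). It comes back to the route at 11, which is saponified to 12 as in the second half of step 5.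

Step 6. The most likely failure is slow cyclopalladation by the weakly coordinating carboxylate, which would let background processes take over. These are electrophilic substitution at C3 or on ring B, ipso displacement of the carboxyl group by electrophilic bromine, and palladium-mediated protodecarboxylation of the doubly ortho-substituted product. The fallback changes the directing group, the metal and the bond first formed. It sets out from 11, isolated for this purpose by working up step 5 before the hydroxide is added. Ester-directed ortho C–H borylation (B2pin2, [Ir(OMe)(cod)]2, tris[3,5-bis(trifluoromethyl)phenyl]phosphine, octane, 80 °C) should give methyl 3-(2,4-dibromophenoxy)-2-methoxy-6-(4,4,5,5-tetramethyl-1,3,2-dioxaborolan-2-yl)benzoate F2. Bromodeboronation (CuBr2, MeOH–H2O, 80 °C) should give methyl 6-bromo-3-(2,4-dibromophenoxy)-2-methoxybenzoate F3. Hydrolysis of the hindered ester (KOH, DMSO–H2O, 90 °C) comes back to the route at 13.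

Step 3. The most likely failure is competing deprotonation of ring B at C3', between its two bromines, by the lithium amide, followed by bromine migration or aryne formation; partial C-silylation is a lesser risk. The fallback replaces the strong base by soft enolisation. It sets out from 3, which with Me3SiOTf (2.2 equiv) and Et3N (2.5 equiv) in Et2O at 0 °C should be silylated twice on oxygen and so converted directly into 6, where it comes back to the route. It makes no compound outside the list (F0).

Step 1. The most likely failure is self-condensation of the enolate of 2 (alkylation of one molecule by another) outrunning attack by the hindered, weakly nucleophilic 2,4-dibromophenoxide. The fallback uses a surrogate of 2 that has no acidic hydrogens. It sets out from 1, which would be alkylated with methyl (2E)-4-bromo-3-methoxybut-2-enoate F4 (K2CO3, acetone, reflux) to give methyl (2E)-4-(2,4-dibromophenoxy)-3-methoxybut-2-enoate F5. Hydrolysis of the enol ether (2 M aq. HCl, THF, 40 °C) comes back to the route at 3.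

## Further compounds

F1 | step 4 | [2-methoxy-3-(methoxycarbonyl)phenyl]boronic acid | COC(=O)c1cccc(B(O)O)c1OC
F2 | step 6 | methyl 3-(2,4-dibromophenoxy)-2-methoxy-6-(4,4,5,5-tetramethyl-1,3,2-dioxaborolan-2-yl)benzoate | COC(=O)c1c(B2OC(C)(C)C(C)(C)O2)ccc(Oc2ccc(Br)cc2Br)c1OC
F3 | step 6 | methyl 6-bromo-3-(2,4-dibromophenoxy)-2-methoxybenzoate | COC(=O)c1c(Br)ccc(Oc2ccc(Br)cc2Br)c1OC
F0 | step 3 | none | none
F4 | step 1 | methyl (2E)-4-bromo-3-methoxybut-2-enoate | CO/C(CBr)=C/C(=O)OC
F5 | step 1 | methyl (2E)-4-(2,4-dibromophenoxy)-3-methoxybut-2-enoate | CO/C(COc1ccc(Br)cc1Br)=C/C(=O)OC
A1 | alternative 1 | 2-(trimethylsilyl)phenyl trifluoromethanesulfonate | C[Si](C)(C)c1ccccc1OS(=O)(=O)C(F)(F)F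
A2 | alternative 1 | 4-bromo-2-methoxyphenol | COc1cc(Br)ccc1O
A3 | alternative 1 | 1,2-dibromo-1,1,2,2-tetrachloroethane | BrC(Cl)(Cl)C(Cl)(Cl)Br
A4 | alternative 1 | 4-bromo-1-(2-bromophenoxy)-2-methoxybenzene | COc1cc(Br)ccc1Oc1ccccc1Br
A5 | alternative 2 | 5-bromo-2H-pyran-2-one (5-bromo-2-pyrone) | O=c1ccc(Br)co1
A6 | alternative 2 | 2-[(2,4-dibromophenoxy)ethynyl]-4,4,5,5-tetramethyl-1,3,2-dioxaborolane | CC1(C)OB(C#COc2ccc(Br)cc2Br)OC1(C)C
A7 | alternative 2 | 2-[5-bromo-2-(2,4-dibromophenoxy)phenyl]-4,4,5,5-tetramethyl-1,3,2-dioxaborolane | CC1(C)OB(c2cc(Br)ccc2Oc2ccc(Br)cc2Br)OC1(C)C
A8 | alternative 2 | 5-bromo-2-(2,4-dibromophenoxy)phenol | Oc1cc(Br)ccc1Oc1ccc(Br)cc1Br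
A9 | alternative 3 | 3,5-dibromo-2H-pyran-2-one (3,5-dibromo-2-pyrone) | O=c1occ(Br)cc1Br
A10 | alternative 3 | 4-bromo-1-(ethynyloxy)-2-methoxybenzene | COc1cc(Br)ccc1OC#C
A11 | alternative 3 | 4-bromo-1-(2,4-dibromophenoxy)-2-methoxybenzene | COc1cc(Br)ccc1Oc1ccc(Br)cc1Br
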